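**Retrosynthetic overview**
1. Target ⇐ acid unmasking of the 4α‑CHO (dioxolane) and 3β‑OH (TBS ether); (E)‑cinnamate ⇐ Heck arylation of a 6β‑acrylate; 6β‑OH ⇐ hydride attack on the α face of trans‑decalin‑6‑one 13.
2. Key step: ring B of 13 ⇐ one‑carbon ring expansion of the hydrindan‑6‑one 8 with 1‑diazo‑2‑methylpropane, inserting CH(i‑Pr) (= C7) between C6 and C8; C5 and C7 are then set by equilibration next to the ketone.
3. C15 ⇐ radical conjugate addition of 1,3‑dioxolane to γ‑silyloxy enone 6 (anti to O3 and to the angular methyl); C3 ⇐ Luche reduction of ene‑dione 4.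
4. 4 ⇐ asymmetric Michael addition/aldol condensation (Robinson annulation) of 3‑methylcyclopentane‑1,2‑dione with methyl vinyl ketone; this sets C10, from which all other centres are relayed.
5. Ring order: the cyclopentane of 1 (future ring B) → ring A (step 1) → ring B by ring expansion (step 6).

Convention and assumption: 1 is drawn as its commercial enol tautomer; positions are quoted in eudesmane numbering (ring A = C1–C5, C10; ring B = C5–C10; C14 = angular methyl; C15 = formyl carbon; β = face of C14), and the target is (3S,4S,5S,6R,7S,10S): 3β‑OH, 4α‑CHO, 5α‑H, 6β‑O‑cinnamoyl, 7β‑i‑Pr, 10β‑Me.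

**Step 1**
Reactants: 1 3‑methylcyclopentane‑1,2‑dione (enol form, 2‑hydroxy‑3‑methylcyclopent‑2‑en‑1‑one); 2 methyl vinyl ketone
Product: 4 (3aR)‑3a‑methyl‑2,3,3a,4‑tetrahydro‑1H‑indene‑1,6(5H)‑dione, via triketone 3 (not isolated)
Conditions: quinine‑derived 3,5‑(CF3)2C6H3 squaramide (10 mol%), CH2Cl2, −20 °C; then p‑TsOH·H2O (0.3 equiv), PhMe, 80 °C
Reagents that add atoms: none
Why: Proposed new method: the acidic enol of 1 is deprotonated by the quinuclidine nitrogen of the bifunctional catalyst, the two squaramide N–H bonds hold the cis O–C=C–C=O unit of the enolate as a chiral ion pair while the ammonium N–H activates 2, so the methyl‑bearing carbon attacks from one face and the quaternary C10 is set as (R) in 3 (the sense has to be confirmed by experiment; the quinidine‑derived catalyst gives the other enantiomer), and acid then closes ring A by aldol condensation of the side‑chain methyl ketone onto the adjacent ring carbonyl (only this six‑membered closure can dehydrate); the closest known reaction type is the cinchona‑catalysed Michael addition of α‑substituted β‑keto esters to enones and of cyclic 1,2‑diones to nitroalkenes, followed by a Robinson‑type aldol condensation.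

**Step 2**
Reactants: 4 (3aR)‑3a‑methyl‑2,3,3a,4‑tetrahydro‑1H‑indene‑1,6(5H)‑dione
Product: 5 (3aR,6S)‑6‑hydroxy‑3a‑methyl‑2,3,3a,4,5,6‑hexahydro‑1H‑inden‑1‑one
Conditions: NaBH4 (0.3 equiv), CeCl3·7H2O (1.0 equiv), MeOH, −78 °C
Reagents that add atoms: none
Why: Luche 1,2‑reduction, in which the cyclohexenone carbonyl (C3) should react faster than the more hindered cyclopentanone carbonyl (C6), and axial hydride delivery on the α face of the half‑chair (as in steroidal 4‑en‑3‑ones) gives the equatorial 3β‑alcohol (3S).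

**Step 3**
Reactants: 5 (3aR,6S)‑6‑hydroxy‑3a‑methyl‑2,3,3a,4,5,6‑hexahydro‑1H‑inden‑1‑one
Product: 6 (3aR,6S)‑6‑[(tert‑butyldimethylsilyl)oxy]‑3a‑methyl‑2,3,3a,4,5,6‑hexahydro‑1H‑inden‑1‑one
Conditions: TBSCl, imidazole, DMF, 25 °C
Reagents that add atoms: tert‑butyldimethylsilyl chloride (TBSCl), CC(C)(C)[Si](C)(C)Cl
Why: Standard silylation of an unhindered secondary allylic alcohol, needed so that only O6 is acylated later; no stereocentre is touched.

**Step 4**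
Reactants: 6 (3aR,6S)‑6‑[(tert‑butyldimethylsilyl)oxy]‑3a‑methyl‑2,3,3a,4,5,6‑hexahydro‑1H‑inden‑1‑one; 7 1,3‑dioxolane
Product: 8 (3aR,6S,7S)‑6‑[(tert‑butyldimethylsilyl)oxy]‑7‑(1,3‑dioxolan‑2‑yl)‑3a‑methyloctahydro‑1H‑inden‑1‑one (C5 epimers at the ring fusion)
Conditions: (n‑Bu4N)4[W10O32] (2 mol%), 7/MeCN (1:1), 390 nm LEDs, 25 °C
Reagents that add atoms: none
Why: Photocatalytic hydrogen‑atom transfer followed by Giese addition: the excited decatungstate abstracts the acetal C–H of 7 and the nucleophilic dioxolan‑2‑yl radical adds to the enone β‑carbon C4 from the α face, anti to the neighbouring OTBS group and to the pseudoaxial angular methyl, which sets C4 (C15 α, trans to O3); the C5 configuration is left open because it is equilibrated in step 6.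

**Step 5**
Reactants: 9 2‑methylpropanal (isobutyraldehyde)
Product: 10 (E)‑(2‑methylpropylidene)hydrazine (isobutyraldehyde hydrazone)
Conditions: N2H4·H2O (5 equiv), EtOH, 0 °C, slow addition of 9; used fresh
Reagents that add atoms: hydrazine (as the monohydrate), NN
Why: Simple hydrazone condensation, with excess hydrazine and inverse addition to keep azine formation low.

**Step 6**
Reactants: 8 (3aR,6S,7S)‑6‑[(tert‑butyldimethylsilyl)oxy]‑7‑(1,3‑dioxolan‑2‑yl)‑3a‑methyloctahydro‑1H‑inden‑1‑one; 10 (E)‑(2‑methylpropylidene)hydrazine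
Product: 13 (2S,4aS,7S,8S,8aS)‑7‑[(tert‑butyldimethylsilyl)oxy]‑8‑(1,3‑dioxolan‑2‑yl)‑4a‑methyl‑2‑(propan‑2‑yl)octahydronaphthalen‑1(2H)‑one, via 1‑diazo‑2‑methylpropane 11 (not isolated), via epimeric decalone mixture 12 (not isolated)
Conditions: DMSO, (COCl)2, Et3N, THF, −78 °C (10 → 11, cold filtered solution); then 8, Sc(OTf)3 (10 mol%), CH2Cl2, −78 to −40 °C; then NaOMe, MeOH, 25 °C
Reagents that add atoms: none
Why: Ring expansion by Lewis‑acid‑catalysed diazoalkane–ketone homologation (Tiffeneau–Demjanov type): 11 adds to the Sc‑bound C6 carbonyl and the less substituted α‑carbon C8 migrates with loss of N2, so CH(i‑Pr) (= C7) is inserted between C6 and C8 and ring B becomes six‑membered; the doubly α‑branched product resists a second insertion, and NaOMe then equilibrates the two centres flanking the ketone to the trans ring fusion (5α‑H) and the equatorial 7β‑isopropyl group.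

**Step 7**
Reactants: 13 (2S,4aS,7S,8S,8aS)‑7‑[(tert‑butyldimethylsilyl)oxy]‑8‑(1,3‑dioxolan‑2‑yl)‑4a‑methyl‑2‑(propan‑2‑yl)octahydronaphthalen‑1(2H)‑one
Product: 14 (1R,2S,4aS,7S,8S,8aS)‑7‑[(tert‑butyldimethylsilyl)oxy]‑8‑(1,3‑dioxolan‑2‑yl)‑4a‑methyl‑2‑(propan‑2‑yl)decahydronaphthalen‑1‑ol
Conditions: LiAlH4, THF, −78 to 0 °C
Reagents that add atoms: none
Why: Hydride reduction in which the axial 10β‑methyl blocks the β face of C6, so hydride enters from the α (equatorial) side and gives the axial 6β‑alcohol (6R), as with 6‑oxo steroids.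

**Step 8**
Reactants: 14 (1R,2S,4aS,7S,8S,8aS)‑7‑[(tert‑butyldimethylsilyl)oxy]‑8‑(1,3‑dioxolan‑2‑yl)‑4a‑methyl‑2‑(propan‑2‑yl)decahydronaphthalen‑1‑ol; 15 prop‑2‑enoyl chloride (acryloyl chloride)
Product: 16 (1R,2S,4aS,7S,8S,8aS)‑7‑[(tert‑butyldimethylsilyl)oxy]‑8‑(1,3‑dioxolan‑2‑yl)‑4a‑methyl‑2‑(propan‑2‑yl)decahydronaphthalen‑1‑yl prop‑2‑enoate
Conditions: Et3N, DMAP (10 mol%), CH2Cl2, 0 to 25 °C
Reagents that add atoms: none
Why: DMAP‑catalysed acylation, where the small and very reactive acid chloride suits the hindered axial alcohol; C6 keeps its configuration.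

**Step 9**
Reactants: 16 (1R,2S,4aS,7S,8S,8aS)‑7‑[(tert‑butyldimethylsilyl)oxy]‑8‑(1,3‑dioxolan‑2‑yl)‑4a‑methyl‑2‑(propan‑2‑yl)decahydronaphthalen‑1‑yl prop‑2‑enoate; 17 iodobenzene
Product: 18 (1R,2S,4aS,7S,8S,8aS)‑7‑[(tert‑butyldimethylsilyl)oxy]‑8‑(1,3‑dioxolan‑2‑yl)‑4a‑methyl‑2‑(propan‑2‑yl)decahydronaphthalen‑1‑yl (2E)‑3‑phenylprop‑2‑enoate
Conditions: Pd(OAc)2 (5 mol%), P(o‑tol)3 (10 mol%), Et3N, MeCN, 80 °C
Reagents that add atoms: none
Why: Mizoroki–Heck arylation of an acrylate, in which syn insertion and syn β‑hydride elimination give only the (E)‑cinnamate; the silyl ether and acetal are inert.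

**Step 10**
Reactants: 18 (1R,2S,4aS,7S,8S,8aS)‑7‑[(tert‑butyldimethylsilyl)oxy]‑8‑(1,3‑dioxolan‑2‑yl)‑4a‑methyl‑2‑(propan‑2‑yl)decahydronaphthalen‑1‑yl (2E)‑3‑phenylprop‑2‑enoate
Product: 19 (1R,2S,4aS,7S,8S,8aS)‑8‑formyl‑7‑hydroxy‑4a‑methyl‑2‑(propan‑2‑yl)decahydronaphthalen‑1‑yl (2E)‑3‑phenylprop‑2‑enoate (CNP0264095.1)
Conditions: 1 M HCl (aq)/THF (1:2), 25 °C
Reagents that add atoms: water, O
Why: Acid hydrolysis removes the dioxolane and the secondary TBS ether in one operation; the equatorial 4α‑CHO is already the thermodynamic epimer, the 3‑OH/4‑H pair is not antiperiplanar (slow dehydration), and the ester is untouched.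

**Compound list**
1 | 3‑methylcyclopentane‑1,2‑dione (enol form, 2‑hydroxy‑3‑methylcyclopent‑2‑en‑1‑one) | CC1=C(O)C(=O)CC1 | starting material
2 | methyl vinyl ketone (but‑3‑en‑2‑one) | CC(=O)C=C | starting material
3 | (R)‑3‑methyl‑3‑(3‑oxobutyl)cyclopentane‑1,2‑dione (triketone, not isolated) | C[C@@]1(CCC(C)=O)CCC(=O)C1=O | intermediate
4 | (3aR)‑3a‑methyl‑2,3,3a,4‑tetrahydro‑1H‑indene‑1,6(5H)‑dione (ene‑dione: C4=C5 conjugated to C3=O and C6=O) | C[C@]12CCC(=O)C=C1C(=O)CC2 | intermediate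
5 | (3aR,6S)‑6‑hydroxy‑3a‑methyl‑2,3,3a,4,5,6‑hexahydro‑1H‑inden‑1‑one (3β‑OH) | C[C@]12CC[C@H](O)C=C1C(=O)CC2 | intermediate
6 | (3aR,6S)‑6‑[(tert‑butyldimethylsilyl)oxy]‑3a‑methyl‑2,3,3a,4,5,6‑hexahydro‑1H‑inden‑1‑one | C[C@]12CC[C@H](O[Si](C)(C)C(C)(C)C)C=C1C(=O)CC2 | intermediate
7 | 1,3‑dioxolane | C1COCO1 | starting material
8 | (3aR,6S,7S)‑6‑[(tert‑butyldimethylsilyl)oxy]‑7‑(1,3‑dioxolan‑2‑yl)‑3a‑methyloctahydro‑1H‑inden‑1‑one (3β‑OTBS, 4α‑dioxolanyl; C5 epimers, centre left open) | C[C@]12CC[C@H](O[Si](C)(C)C(C)(C)C)[C@@H](C3OCCO3)C1C(=O)CC2 | intermediate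
9 | 2‑methylpropanal (isobutyraldehyde) | CC(C)C=O | starting material
10 | (E)‑(2‑methylpropylidene)hydrazine | CC(C)/C=N/N | intermediate
11 | 1‑diazo‑2‑methylpropane (not isolated) | CC(C)C=[N+]=[N-] | intermediate
12 | (4aS,7S,8S)‑7‑[(tert‑butyldimethylsilyl)oxy]‑8‑(1,3‑dioxolan‑2‑yl)‑4a‑methyl‑2‑(propan‑2‑yl)octahydronaphthalen‑1(2H)‑one, mixture of C5/C7 epimers (not isolated) | CC(C)C1CC[C@@]2(C)CC[C@H](O[Si](C)(C)C(C)(C)C)[C@@H](C3OCCO3)C2C1=O | intermediate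
13 | (2S,4aS,7S,8S,8aS)‑7‑[(tert‑butyldimethylsilyl)oxy]‑8‑(1,3‑dioxolan‑2‑yl)‑4a‑methyl‑2‑(propan‑2‑yl)octahydronaphthalen‑1(2H)‑one (trans‑decalin‑6‑one; 5α‑H, 7β‑i‑Pr, 10β‑Me) | CC(C)[C@@H]1CC[C@@]2(C)CC[C@H](O[Si](C)(C)C(C)(C)C)[C@@H](C3OCCO3)[C@@H]2C1=O | intermediate
14 | (1R,2S,4aS,7S,8S,8aS)‑7‑[(tert‑butyldimethylsilyl)oxy]‑8‑(1,3‑dioxolan‑2‑yl)‑4a‑methyl‑2‑(propan‑2‑yl)decahydronaphthalen‑1‑ol (6β‑OH, axial) | CC(C)[C@@H]1CC[C@@]2(C)CC[C@H](O[Si](C)(C)C(C)(C)C)[C@@H](C3OCCO3)[C@@H]2[C@@H]1O | intermediate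
15 | prop‑2‑enoyl chloride (acryloyl chloride) | C=CC(=O)Cl | starting material
16 | (1R,2S,4aS,7S,8S,8aS)‑7‑[(tert‑butyldimethylsilyl)oxy]‑8‑(1,3‑dioxolan‑2‑yl)‑4a‑methyl‑2‑(propan‑2‑yl)decahydronaphthalen‑1‑yl prop‑2‑enoate | CC(C)[C@@H]1CC[C@@]2(C)CC[C@H](O[Si](C)(C)C(C)(C)C)[C@@H](C3OCCO3)[C@@H]2[C@@H]1OC(=O)C=C | intermediate
17 | iodobenzene | Ic1ccccc1 | starting material
18 | (1R,2S,4aS,7S,8S,8aS)‑7‑[(tert‑butyldimethylsilyl)oxy]‑8‑(1,3‑dioxolan‑2‑yl)‑4a‑methyl‑2‑(propan‑2‑yl)decahydronaphthalen‑1‑yl (2E)‑3‑phenylprop‑2‑enoate | CC(C)[C@@H]1CC[C@@]2(C)CC[C@H](O[Si](C)(C)C(C)(C)C)[C@@H](C3OCCO3)[C@@H]2[C@@H]1OC(=O)/C=C/c1ccccc1 | intermediate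
19 | (1R,2S,4aS,7S,8S,8aS)‑8‑formyl‑7‑hydroxy‑4a‑methyl‑2‑(propan‑2‑yl)decahydronaphthalen‑1‑yl (2E)‑3‑phenylprop‑2‑enoate | CC(C)[C@@H]1CC[C@@]2(C)CC[C@H](O)[C@@H](C=O)[C@@H]2[C@@H]1OC(=O)/C=C/c1ccccc1 | target

**Step count and risks**
Total steps: 10. Longest linear sequence: 9 (steps 1, 2, 3, 4, 6, 7, 8, 9, 10); step 5 is a one‑step side branch.

Risk 1, step 1 (the proposed new reaction). The enantioselectivity is unproven, 1 may react at its unsubstituted α‑carbon, and the enolic adduct may add a second molecule of 2. The fallback uses known chemistry; it sets out from 2 and commercial 2‑methylcyclopentanone (in place of 1) and comes back at 4. Condensation with (R)‑1‑phenylethylamine (PhMe, Dean–Stark) gives (R)‑N‑(2‑methylcyclopentylidene)‑1‑phenylethanamine F1. Its secondary enamine tautomer adds to 2 at the more substituted carbon (chiral‑imine Michael addition, THF, 25 °C) to give (R)‑N‑[(2S)‑2‑methyl‑2‑(3‑oxobutyl)cyclopentylidene]‑1‑phenylethanamine F2. Aqueous AcOH hydrolyses this to (S)‑2‑methyl‑2‑(3‑oxobutyl)cyclopentan‑1‑one F3, and KOH/MeOH aldol condensation gives (S)‑7a‑methyl‑1,2,3,6,7,7a‑hexahydro‑5H‑inden‑5‑one F4. Oxidation of its only allylic (γ) methylene with Rh2(cap)4 (dirhodium tetracaprolactamate, 1 mol%), t‑BuOOH, K2CO3, CH2Cl2 gives 4.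

Risk 2, step 2. The two conjugated carbonyls of 4 may not be differentiated well enough.

Risk 3, step 6. Addition to the hindered C6 carbonyl may be slow, the unstabilised diazoalkane is awkward to handle, and some C5 migration is possible. The fallback sets out from 8 and comes back at 13; it is still a one‑carbon ring expansion but uses a stabilised diazo compound. Ethyl diazoacetate with BF3·OEt2 (Et2O, 0 °C) inserts CH(CO2Et) on the CH2 side to give ethyl (4aS,7S,8S)‑7‑[(tert‑butyldimethylsilyl)oxy]‑8‑(1,3‑dioxolan‑2‑yl)‑4a‑methyl‑1‑oxodecahydronaphthalene‑2‑carboxylate F5. C‑Alkylation (NaH, 2‑iodopropane, DMF, 60 °C) gives ethyl (4aS,7S,8S)‑7‑[(tert‑butyldimethylsilyl)oxy]‑8‑(1,3‑dioxolan‑2‑yl)‑4a‑methyl‑1‑oxo‑2‑(propan‑2‑yl)decahydronaphthalene‑2‑carboxylate F6. Krapcho dealkoxycarbonylation (LiCl, wet DMSO, 150 °C) gives the mixture 12, which NaOMe/MeOH equilibrates to 13.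

**Further compounds**
F1 | step 1 | (R)‑N‑(2‑methylcyclopentylidene)‑1‑phenylethanamine | C[C@@H](N=C1CCCC1C)c1ccccc1
F2 | step 1 | (R)‑N‑[(2S)‑2‑methyl‑2‑(3‑oxobutyl)cyclopentylidene]‑1‑phenylethanamine | C[C@@H](N=C1CCC[C@@]1(C)CCC(C)=O)c1ccccc1
F3 | step 1 | (S)‑2‑methyl‑2‑(3‑oxobutyl)cyclopentan‑1‑one | C[C@@]1(CCC(C)=O)CCCC1=O
F4 | step 1 | (S)‑7a‑methyl‑1,2,3,6,7,7a‑hexahydro‑5H‑inden‑5‑one | C[C@]12CCC(=O)C=C1CCC2
F5 | step 6 | ethyl (4aS,7S,8S)‑7‑[(tert‑butyldimethylsilyl)oxy]‑8‑(1,3‑dioxolan‑2‑yl)‑4a‑methyl‑1‑oxodecahydronaphthalene‑2‑carboxylate | CCOC(=O)C1CC[C@@]2(C)CC[C@H](O[Si](C)(C)C(C)(C)C)[C@@H](C3OCCO3)C2C1=O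
F6 | step 6 | ethyl (4aS,7S,8S)‑7‑[(tert‑butyldimethylsilyl)oxy]‑8‑(1,3‑dioxolan‑2‑yl)‑4a‑methyl‑1‑oxo‑2‑(propan‑2‑yl)decahydronaphthalene‑2‑carboxylate | CCOC(=O)C1(C(C)C)CC[C@@]2(C)CC[C@H](O[Si](C)(C)C(C)(C)C)[C@@H](C3OCCO3)C2C1=O
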